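Ferugin (daucane numbering) is traced back to an 8-oxabicyclo[3.2.1]octenone. In its seven-membered ring the C6 oxygen, the C7–C8 unit bearing C14 and the C9 oxygen correspond to ketone, enone alkene and ether bridge, and the C1–C5 bond is the edge shared with the cyclopentane. An intramolecular oxidopyrylium–alkene (5+2) cycloaddition forms C1–C5 and C9–C10 in one operation, closes both carbocycles and sets C1, C5 and C9 from the single stereocentre C4. Its precursor is an Achmatowicz-derived acetoxypyranone whose carbon next to the ring oxygen carries the R-configured C4 carbinol (triethylsilyl ether, isopropyl group) and a 3-methylbut-3-enyl chain; the ether bridge of the adduct later becomes the C9 hydroxyl.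

Key step: step 10

Conventions: C1 is the angular-methyl carbon, C4 the isopropyl carbinol, C5 the ring-fusion CH, C6 the ester carbon, C8 the methylidene carbon, C9 the free carbinol, C14 the exocyclic CH2 and C15 the angular methyl; β is the face of C15. The target is (1R,4R,5S,6S,9S).
Assumption: 2-methylallylmagnesium chloride is bought as its THF solution.

Step 1
Reactants: 1 isovaleraldehyde (3-methylbutanal)
Product: 2 2-isopropylacrolein (3-methyl-2-methylidenebutanal)
Conditions: 37% aq. CH2O, pyrrolidine (10 mol %), propionic acid (10 mol %), i-PrOH, 45 °C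
Reagents that add atoms: formaldehyde, C=O
Why: Amine-catalysed Mannich condensation and elimination (α-methylenation of an aldehyde) turns the α-CH2 of the linear aldehyde into the C=CH2 unit that becomes C3; no stereocentre is formed.

Step 2
Reactants: 2 2-isopropylacrolein
Product: 3 3-methyl-2-methylidenebutan-1-ol
Conditions: NaBH4, CeCl3·7H2O, MeOH, 0 °C
Reagents that add atoms: none
Why: Luche reduction delivers hydride 1,2 to the enal carbonyl and leaves the 1,1-disubstituted alkene untouched; no stereocentre is formed.

Step 3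
Reactants: 3 3-methyl-2-methylidenebutan-1-ol
Product: 4 (R)-[2-(propan-2-yl)oxiran-2-yl]methanol
Conditions: Ti(OiPr)4 (10 mol %), D-(−)-diisopropyl tartrate (12 mol %), t-BuOOH, 4 Å MS, CH2Cl2, −20 °C
Reagents that add atoms: tert-butyl hydroperoxide, CC(C)(C)OO
Why: Sharpless asymmetric epoxidation of a 2-substituted allylic alcohol, in which the titanium tartrate complex binds the hydroxyl and delivers the peroxide oxygen to one alkene face; the D-(−)-tartrate is chosen because the L-(+)-ester gives (S)-2-alkylglycidols, so the R centre that becomes C4 is set here by the catalyst.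

Step 4
Reactants: 4 (R)-[2-(propan-2-yl)oxiran-2-yl]methanol; 5 2-methylallylmagnesium chloride
Product: 6 (R)-5-methyl-2-(propan-2-yl)hex-5-ene-1,2-diol
Conditions: 5 (3 equiv), CuBr·SMe2 (10 mol %), THF, −30 → 0 °C; aq. NH4Cl
Reagents that add atoms: none
Why: Copper-catalysed Grignard opening (SN2) of the 2,2-disubstituted epoxide occurs at its unsubstituted CH2 after the first equivalent has deprotonated the hydroxyl; the C4–O bond is not broken, so C4 keeps its configuration, and allylic transposition of the methallyl nucleophile is degenerate.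

Step 5
Reactants: 6 (R)-5-methyl-2-(propan-2-yl)hex-5-ene-1,2-diol
Product: 7 (R)-5-methyl-2-(propan-2-yl)-1,2-bis(triethylsilyloxy)hex-5-ene
Conditions: TESOTf (2.5 equiv), 2,6-lutidine, CH2Cl2, −78 → 0 °C
Reagents that add atoms: triethylsilyl trifluoromethanesulfonate, CC[Si](CC)(CC)OS(=O)(=O)C(F)(F)F
Why: A silyl triflate with a hindered pyridine base silylates both the primary and the tertiary hydroxyl (standard silyl ether formation); C4 is untouched.

Step 6
Reactants: 7 (R)-5-methyl-2-(propan-2-yl)-1,2-bis(triethylsilyloxy)hex-5-ene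
Product: 8 (R)-5-methyl-2-(propan-2-yl)-2-(triethylsilyloxy)hex-5-enal
Conditions: (COCl)2 (4 equiv), DMSO (8 equiv), CH2Cl2, −78 → −30 °C; then Et3N, −78 → 0 °C
Reagents that add atoms: none
Why: Swern oxidation applied to a primary triethylsilyl ether: the unhindered ether oxygen is activated by the chlorosulfonium salt, loses its silyl group and is oxidised to the aldehyde, while the tertiary silyl ether is too hindered to react; the aldehyde has no α-hydrogen, so C4 cannot epimerise.

Step 7
Reactants: 8 (R)-5-methyl-2-(propan-2-yl)-2-(triethylsilyloxy)hex-5-enal; 9 3-methylfuran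
Product: 11 (2R)-5-methyl-1-(4-methylfuran-2-yl)-2-(propan-2-yl)-2-(triethylsilyloxy)hex-5-en-1-ol as both C1 epimers, via 4-methyl-2-furyllithium 10 (not isolated)
Conditions: 9 (1.6 equiv), sec-BuLi (1.5 equiv), THF, −78 → −20 °C; then 8, −78 °C; aq. NH4Cl at −78 °C
Reagents that add atoms: none
Why: α-Lithiation of the furan at its less hindered and more acidic C5–H, remote from the methyl group (any 3-methyl-2-furyl isomer would be removed by chromatography), is followed by 1,2-addition to the non-enolisable aldehyde; the new carbinol centre (C5) may form as a mixture because it becomes planar in step 10, and the cold quench should prevent a 1,4-shift of the silyl group to the new alkoxide.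

Step 8
Reactants: 11 (2R)-5-methyl-1-(4-methylfuran-2-yl)-2-(propan-2-yl)-2-(triethylsilyloxy)hex-5-en-1-ol
Product: 12 6-hydroxy-5-methyl-2-[(3R)-2,6-dimethyl-3-(triethylsilyloxy)hept-6-en-3-yl]-2H-pyran-3(6H)-one as a mixture of ring epimers
Conditions: NBS (1.05 equiv), NaHCO3, NaOAc, THF/H2O (4:1), 0 °C
Reagents that add atoms: water, O
Why: Achmatowicz rearrangement: NBS oxidises the electron-rich furan much faster than the isolated 1,1-disubstituted alkene, the ring opens to the cis-enedione and the carbinol hydroxyl closes the pyranone hemiacetal; both pyranone sp3 centres are mixtures that are erased in step 10.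

Step 9
Reactants: 12 6-hydroxy-5-methyl-2-[(3R)-2,6-dimethyl-3-(triethylsilyloxy)hept-6-en-3-yl]-2H-pyran-3(6H)-one
Product: 13 6-acetoxy-5-methyl-2-[(3R)-2,6-dimethyl-3-(triethylsilyloxy)hept-6-en-3-yl]-2H-pyran-3(6H)-one as a mixture of ring epimers
Conditions: Ac2O, pyridine, DMAP (5 mol %), CH2Cl2, 0 °C
Reagents that add atoms: acetic anhydride, CC(=O)OC(C)=O
Why: DMAP-catalysed acetylation of the anomeric hydroxyl installs the leaving group needed for ylide formation; the epimer mixture is carried on.

Step 10
Reactants: 13 6-acetoxy-5-methyl-2-[(3R)-2,6-dimethyl-3-(triethylsilyloxy)hept-6-en-3-yl]-2H-pyran-3(6H)-one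
Product: 15 5α,9α-epoxy-4β-(triethylsilyloxy)dauc-7-en-6-one, via oxidopyrylium ylide 14 (not isolated)
Conditions: DBU (1.5 equiv), MeCN (0.01 M), 23 → 60 °C
Reagents that add atoms: none
Why: DBU removes the acidic C5 proton and acetate leaves from C9, which gives the 3-oxidopyrylium 14 with both former pyranone stereocentres planar (the epimer mixture converges), and this ylide adds suprafacially through C5 and C9 to the tethered 1,1-disubstituted alkene in a concerted, thermally allowed dipolar (5+2) cycloaddition. The closest known reaction type is the intramolecular oxidopyrylium–alkene cycloaddition of Achmatowicz-derived acetoxypyranones carrying a three-atom tether. The cyclopentane closes in a 5-exo sense, C5 bonding to the internal alkene carbon C1 through the C4–C3–C2 tether, and the cycloheptene closes with the second bond C9–C10 as the carbocyclic perimeter (C1, C5 to C10) of the oxabicycle. C5 and C9 are held cis by the one-atom oxygen bridge, C1 is fixed by the tether, which reaches only the exo positions (C2 syn and C15 anti to the bridge), and the sense of all three relative to C4 follows from the ylide face that the alkene reaches. The selectivity needed is this facial choice: in the reacting rotamer about C4–C5 one C4 substituent must lie beside the C6 oxido oxygen and one beside the ring oxygen, and the compact C4–O bond (long O–Si bond, silyl group turned outward) should take the crowded oxido side while the branched isopropyl group takes the open side, which gives the 4β-silyloxy/5α,9α-bridge relationship of 15. Regiochemistry needs no control because the tether length allows only the C1–C5/C9–C10 mode.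

Step 11
Reactants: 15 5α,9α-epoxy-4β-(triethylsilyloxy)dauc-7-en-6-one
Product: 17 5α,9α-epoxy-4β-(triethylsilyloxy)dauc-8(14)-en-6-one, via potassium dienolate 16 (not isolated)
Conditions: KN(SiMe3)2 (1.3 equiv), THF, −78 °C; then AcOH in THF, −78 °C
Reagents that add atoms: none
Why: Because C5 is a fully substituted bridgehead, the only acidic position of the enone is the γ-methyl group C14, so the amide base gives the extended dienolate 16, and kinetic protonation of a dienolate occurs at the α-carbon (C7), which is the classical deconjugative protonation and moves the alkene to C8=C14 without touching a stereocentre.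

Step 12
Reactants: 17 5α,9α-epoxy-4β-(triethylsilyloxy)dauc-8(14)-en-6-one
Product: 19 9α-hydroxy-4β-(triethylsilyloxy)-5αH-dauc-8(14)-en-6-one, via samarium enolate 18 (not isolated)
Conditions: SmI2 (2.5 equiv), THF/MeOH (4:1), −78 °C; pH 7 buffer
Reagents that add atoms: none
Why: SmI2 reduces the ketone to a ketyl that expels the α-alkoxy substituent (reductive cleavage of an α-heterosubstituted ketone, known for oxa-bridged cycloadducts), which breaks C5–O, leaves the C9 oxygen with its configuration and gives the trivalent samarium enolate 18; this should be protonated at C5 on the α face just vacated by the bridge, where the C9 hydroxyl or its bound methanol can relay the proton and the opposite face is screened by C15 and the silyl ether, giving the trans ring fusion.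

Step 13
Reactants: 19 9α-hydroxy-4β-(triethylsilyloxy)-5αH-dauc-8(14)-en-6-one
Product: 20 4β,9α-dihydroxy-5αH-dauc-8(14)-en-6-one
Conditions: HF·pyridine, pyridine, THF, 0 → 23 °C
Reagents that add atoms: none
Why: Fluoride cleavage of the tertiary triethylsilyl ether under buffered, weakly acidic conditions, chosen to avoid base that could open the β-hydroxy ketone by retro-aldol reaction or move the C8=C14 alkene into conjugation; no stereocentre changes.

Step 14
Reactants: 20 4β,9α-dihydroxy-5αH-dauc-8(14)-en-6-one
Product: 21 9α-(tert-butyldimethylsilyloxy)-4β-hydroxy-5αH-dauc-8(14)-en-6-one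
Conditions: TBSCl (1.3 equiv), imidazole, DMF, 0 → 23 °C
Reagents that add atoms: tert-butyldimethylsilyl chloride, CC(C)(C)[Si](C)(C)Cl
Why: Silyl chloride and imidazole silylate the secondary allylic C9 hydroxyl and leave the hindered tertiary C4 hydroxyl free (chemoselective silyl ether formation), so that only the C4 hydroxyl can direct the next step and only C6 is acylated later.

Step 15
Reactants: 21 9α-(tert-butyldimethylsilyloxy)-4β-hydroxy-5αH-dauc-8(14)-en-6-one
Product: 22 9α-(tert-butyldimethylsilyloxy)-5αH-dauc-8(14)-ene-4β,6α-diol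
Conditions: Me4NBH(OAc)3 (5 equiv), MeCN/AcOH (1:1), −30 → 0 °C
Reagents that add atoms: none
Why: Evans–Saksena directed reduction: the C4 hydroxyl exchanges onto boron and delivers hydride intramolecularly to the β face of the C6 ketone, which gives the 6α alcohol anti to the 4β hydroxyl, while the reagent does not reduce ketones intermolecularly and the silylated C9 oxygen cannot compete.

Step 16
Reactants: 23 4-hydroxybenzoic acid
Product: 25 4-(tert-butyldimethylsilyloxy)benzoic acid, via silyl ester 24 (not isolated)
Conditions: TBSCl (2.3 equiv), imidazole, DMF, 23 °C; then AcOH/THF/H2O (3:1:1), 23 °C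
Reagents that add atoms: tert-butyldimethylsilyl chloride, CC(C)(C)[Si](C)(C)Cl
Why: Exhaustive silylation followed by mild aqueous acid, which hydrolyses the labile silyl ester and leaves the aryl silyl ether (standard selective deprotection); no stereocentre is involved.

Step 17
Reactants: 22 9α-(tert-butyldimethylsilyloxy)-5αH-dauc-8(14)-ene-4β,6α-diol; 25 4-(tert-butyldimethylsilyloxy)benzoic acid
Product: 26 6α-[4-(tert-butyldimethylsilyloxy)benzoyloxy]-9α-(tert-butyldimethylsilyloxy)-5αH-dauc-8(14)-en-4β-ol
Conditions: EDC·HCl (2 equiv), DMAP (1 equiv), CH2Cl2, 23 °C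
Reagents that add atoms: none
Why: Carbodiimide and DMAP acylation (Steglich esterification) of the only secondary hydroxyl, the tertiary C4 hydroxyl being unreactive; the C6–O bond is not broken, so the configuration is retained.

Step 18
Reactants: 26 6α-[4-(tert-butyldimethylsilyloxy)benzoyloxy]-9α-(tert-butyldimethylsilyloxy)-5αH-dauc-8(14)-en-4β-ol
Product: 27 ferugin, 4β,9α-dihydroxy-6α-(4-hydroxybenzoyloxy)-5αH-dauc-8(14)-ene
Conditions: HF·pyridine, pyridine, THF, 0 → 23 °C
Reagents that add atoms: none
Why: HF·pyridine cleaves the aryl and the secondary allylic silyl ethers in one operation under conditions that should neither hydrolyse nor migrate the benzoate ester nor isomerise the exocyclic alkene; no stereocentre changes.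

Compound list
1 | isovaleraldehyde (3-methylbutanal) | CC(C)CC=O | starting material
2 | 2-isopropylacrolein (3-methyl-2-methylidenebutanal) | C=C(C=O)C(C)C | intermediate
3 | 3-methyl-2-methylidenebutan-1-ol | C=C(CO)C(C)C | intermediate
4 | (R)-[2-(propan-2-yl)oxiran-2-yl]methanol | C1O[C@@]1(CO)C(C)C | intermediate
5 | 2-methylallylmagnesium chloride | C=C(C)C[Mg]Cl | starting material
6 | (R)-5-methyl-2-(propan-2-yl)hex-5-ene-1,2-diol | C=C(C)CC[C@@](CO)(O)C(C)C | intermediate
7 | (R)-5-methyl-2-(propan-2-yl)-1,2-bis(triethylsilyloxy)hex-5-ene | C=C(C)CC[C@@](CO[Si](CC)(CC)CC)(O[Si](CC)(CC)CC)C(C)C | intermediate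
8 | (R)-5-methyl-2-(propan-2-yl)-2-(triethylsilyloxy)hex-5-enal | C=C(C)CC[C@@](C=O)(O[Si](CC)(CC)CC)C(C)C | intermediate
9 | 3-methylfuran | Cc1ccoc1 | starting material
10 | 4-methyl-2-furyllithium | [Li]c1cc(C)co1 | intermediate
11 | (2R)-5-methyl-1-(4-methylfuran-2-yl)-2-(propan-2-yl)-2-(triethylsilyloxy)hex-5-en-1-ol, both C1 epimers | C=C(C)CC[C@@](C(O)c1cc(C)co1)(O[Si](CC)(CC)CC)C(C)C | intermediate
12 | 6-hydroxy-5-methyl-2-[(3R)-2,6-dimethyl-3-(triethylsilyloxy)hept-6-en-3-yl]-2H-pyran-3(6H)-one, ring epimers | C=C(C)CC[C@@](C1OC(O)C(C)=CC1=O)(O[Si](CC)(CC)CC)C(C)C | intermediate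
13 | 6-acetoxy-5-methyl-2-[(3R)-2,6-dimethyl-3-(triethylsilyloxy)hept-6-en-3-yl]-2H-pyran-3(6H)-one, ring epimers | C=C(C)CC[C@@](C1OC(OC(C)=O)C(C)=CC1=O)(O[Si](CC)(CC)CC)C(C)C | intermediate
14 | 5-methyl-2-[(3R)-2,6-dimethyl-3-(triethylsilyloxy)hept-6-en-3-yl]pyrylium-3-olate (oxidopyrylium ylide) | C=C(C)CC[C@@](c1[o+]cc(C)cc1[O-])(O[Si](CC)(CC)CC)C(C)C | intermediate
15 | 5α,9α-epoxy-4β-(triethylsilyloxy)dauc-7-en-6-one (C15 β) | CC1=CC(=O)[C@]2(O3)[C@](C)(CC[C@@]2(O[Si](CC)(CC)CC)C(C)C)C[C@@H]13 | intermediate
16 | potassium 5α,9α-epoxy-4β-(triethylsilyloxy)dauca-6,8(14)-dien-6-olate | C=C1C=C([O-])[C@]2(O3)[C@](C)(CC[C@@]2(O[Si](CC)(CC)CC)C(C)C)C[C@@H]13.[K+] | intermediate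
17 | 5α,9α-epoxy-4β-(triethylsilyloxy)dauc-8(14)-en-6-one | C=C1CC(=O)[C@]2(O3)[C@](C)(CC[C@@]2(O[Si](CC)(CC)CC)C(C)C)C[C@@H]13 | intermediate
18 | trivalent samarium enolate and alkoxide of 4β-(triethylsilyloxy)dauca-5,8(14)-diene-6,9α-diol (SmI2 on each oxygen) | C=C1CC(O[Sm](I)I)=C2[C@](C)(CC[C@@]2(O[Si](CC)(CC)CC)C(C)C)C[C@@H]1O[Sm](I)I | intermediate
19 | 9α-hydroxy-4β-(triethylsilyloxy)-5αH-dauc-8(14)-en-6-one | C=C1CC(=O)[C@@H]2[C@](C)(CC[C@@]2(O[Si](CC)(CC)CC)C(C)C)C[C@@H]1O | intermediate
20 | 4β,9α-dihydroxy-5αH-dauc-8(14)-en-6-one | C=C1CC(=O)[C@@H]2[C@](C)(CC[C@@]2(O)C(C)C)C[C@@H]1O | intermediate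
21 | 9α-(tert-butyldimethylsilyloxy)-4β-hydroxy-5αH-dauc-8(14)-en-6-one | C=C1CC(=O)[C@@H]2[C@](C)(CC[C@@]2(O)C(C)C)C[C@@H]1O[Si](C)(C)C(C)(C)C | intermediate
22 | 9α-(tert-butyldimethylsilyloxy)-5αH-dauc-8(14)-ene-4β,6α-diol | C=C1C[C@H](O)[C@@H]2[C@](C)(CC[C@@]2(O)C(C)C)C[C@@H]1O[Si](C)(C)C(C)(C)C | intermediate
23 | 4-hydroxybenzoic acid | O=C(O)c1ccc(O)cc1 | starting material
24 | tert-butyldimethylsilyl 4-(tert-butyldimethylsilyloxy)benzoate | CC(C)(C)[Si](C)(C)OC(=O)c1ccc(O[Si](C)(C)C(C)(C)C)cc1 | intermediate
25 | 4-(tert-butyldimethylsilyloxy)benzoic acid | O=C(O)c1ccc(O[Si](C)(C)C(C)(C)C)cc1 | intermediate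
26 | 6α-[4-(tert-butyldimethylsilyloxy)benzoyloxy]-9α-(tert-butyldimethylsilyloxy)-5αH-dauc-8(14)-en-4β-ol | C=C1C[C@H](OC(=O)c2ccc(O[Si](C)(C)C(C)(C)C)cc2)[C@@H]2[C@](C)(CC[C@@]2(O)C(C)C)C[C@@H]1O[Si](C)(C)C(C)(C)C | intermediate
27 | ferugin, (1R,4R,5S,6S,9S)-4β,9α-dihydroxy-6α-(4-hydroxybenzoyloxy)-5αH-dauc-8(14)-ene | C=C1C[C@H](OC(=O)c2ccc(O)cc2)[C@@H]2[C@](C)(CC[C@@]2(O)C(C)C)C[C@@H]1O | target

Total step count: 18. Longest linear sequence: 17 steps (steps 1 to 15, 17 and 18, from isovaleraldehyde); step 16 is a one-step side branch.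

Steps most likely to fail

Step 10. The alkene may reach the wrong face of the ylide, because the silyloxy and isopropyl groups on C4 differ only moderately in their demand for the position beside the oxido oxygen. The congested C1–C5 bond, which joins two fully substituted carbons next to quaternary C4, may also form so slowly that the ylide dimerises. The fallback replaces steric control by hydrogen-bond control. It sets out from 13, whose silyl ether is removed with buffered HF·pyridine to give 6-acetoxy-2-[(3R)-3-hydroxy-2,6-dimethylhept-6-en-3-yl]-5-methyl-2H-pyran-3(6H)-one F1. In the ylide formed from it with DBU in dilute MeCN, the C4 hydroxyl can donate a hydrogen bond to the C6 oxido oxygen through a six-membered chelate. This locks the C4–O bond on the oxido side and should give 5α,9α-epoxy-4β-hydroxydauc-7-en-6-one F2. Silylation with TESOTf and 2,6-lutidine then returns to 15.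

Step 12. The samarium enolate may be protonated on the β face, which gives the cis ring fusion, or it may expel the β-silyloxy group; a wrong C5 centre cannot be equilibrated later without drawing the C8=C14 alkene into conjugation. The fallback puts C5 under thermodynamic control while the enone is still conjugated. It sets out from 15, which SmI2 in THF/MeOH opens at C5–O to 9α-hydroxy-4β-(triethylsilyloxy)dauc-7-en-6-one as a C5 epimer mixture F3. Brief treatment with DBU in toluene equilibrates C5 through the enol and should favour the trans-fused isomer 9α-hydroxy-4β-(triethylsilyloxy)-5αH-dauc-7-en-6-one F4, in which C6 lies anti to the isopropyl group. KN(SiMe3)2 (2.2 equiv, THF, −78 °C) then forms the alkoxide and the extended dienolate, the hindered C5–H being removed more slowly than a C14 hydrogen, and a cold acetic acid quench protonates C7 and gives 19, where the route resumes.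

Step 11. γ-Deprotonation may be incomplete, or the dienolate may be protonated at C14, which returns 15. The fallback reaches the deconjugated ketone reductively. It sets out from 15, whose allylic γ-methyl group is brominated under Wohl–Ziegler conditions (NBS, AIBN, PhCF3, 80 °C) to 14-bromo-5α,9α-epoxy-4β-(triethylsilyloxy)dauc-7-en-6-one F5. SmI2 (5 equiv, THF/MeOH, −78 °C) reduces the allylic bromide to the samarium dienolate regiospecifically, methanol protonates it at C7, and further reagent cleaves C5–O in the same flask. The route is rejoined at 19, with steps 11 and 12 merged.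

Further compounds
F1 | step 10 | 6-acetoxy-2-[(3R)-3-hydroxy-2,6-dimethylhept-6-en-3-yl]-5-methyl-2H-pyran-3(6H)-one | C=C(C)CC[C@@](C1OC(OC(C)=O)C(C)=CC1=O)(O)C(C)C
F2 | step 10 | 5α,9α-epoxy-4β-hydroxydauc-7-en-6-one | CC1=CC(=O)[C@]2(O3)[C@](C)(CC[C@@]2(O)C(C)C)C[C@@H]13
F3 | step 12 | 9α-hydroxy-4β-(triethylsilyloxy)dauc-7-en-6-one, C5 epimer mixture | CC1=CC(=O)C2[C@](C)(CC[C@@]2(O[Si](CC)(CC)CC)C(C)C)C[C@@H]1O
F4 | step 12 | 9α-hydroxy-4β-(triethylsilyloxy)-5αH-dauc-7-en-6-one | CC1=CC(=O)[C@@H]2[C@](C)(CC[C@@]2(O[Si](CC)(CC)CC)C(C)C)C[C@@H]1O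
F5 | step 11 | 14-bromo-5α,9α-epoxy-4β-(triethylsilyloxy)dauc-7-en-6-one | BrCC1=CC(=O)[C@]2(O3)[C@](C)(CC[C@@]2(O[Si](CC)(CC)CC)C(C)C)C[C@@H]13
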